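A direct plan would buy the ring as (R)-4-(tert-butyldimethylsilyloxy)cyclopent-2-enone A1, let its stereocentre steer a 1,2-addition of the ω-chain (C12), oxidise that stereocentre away, chlorinate the enone and silylate to the chlorocyclopentenone A2.
It would then make C7–C8 by an anti-aldol of the enolate of A2 with the achiral enal A3 to give the allylic alcohol A4, dihydroxylate the 5E alkene under direction by the C7 hydroxyl and acetylate the three secondary alcohols.
Weakest, first: the stereo-relay from A1 to A2, about eight operations in which a purchased stereocentre is used once and then destroyed, all to reach a small chlorocyclopentenone.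
Second: the aldol that makes C7–C8, because the face of C8 is chosen only by OSiMe3 versus CH2R on a quaternary carbon (a small bias) and the β-silyloxy enolate can eliminate.
Third: the hydroxyl-directed osmylation, which needs stoichiometric OsO4 on late material carrying three alkenes and sets C5 and C6 at once with no means of correction.

Plan of the new route:
Bonds cut: the ring bond C8–C12 together with C12–OH (key step); C8–C9 and C4–C5 (two ketone syntheses on one D-tartrate diamide that supplies C5–C8 with C6 and C7 already set); C12–C13 (alkylation of a chlorofuran).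
Enabling feature: the C9 ketone, the C10(Cl)=C11 alkene, the C12 tertiary carbinol and the C8–H methine of the cyclopentenone are, atom for atom, what a furan-2-yl carbinol gives on acid/water rearrangement (furan O1–C2 → C9=O, C3–Cl → C10–Cl, C4 → C11, C5 with the octenyl group → C12–OH, carbinol carbon → C8).
Ring order: the cyclopentenone, the only ring of the target, is the last skeletal event; until then the molecule is an open chain carrying a 2,3,5-trisubstituted furan.
The key step is stereoconvergent and dynamic: both C8 epimers of the precursor ionise to one cation, C12 is set by the conrotation under the influence of C7, and C8, being α to the new ketone, is equilibrated to the trans-dialkyl arrangement.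
The weak steps do not arise: no stereocentre is bought to be erased; C7–C8 exists before the ring, so there is no aldol; C6/C7 come from tartrate and C5 from a Felkin reduction of a robust acyclic ketone, so no osmium meets late material; the chlorine arrives on the furan.

Key step: step 9

Assumption: prostanoid numbering (C1 = ester carbon … C20) labels the atoms; (2Z)-oct-2-en-1-ol, 3-bromofuran, the acetonide of dimethyl D-tartrate and trimethyl 4-bromoorthobutyrate are taken as purchasable.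

Step 1
Reactants: 1 (2Z)-oct-2-en-1-ol
Product: 2 (2Z)-1-bromooct-2-ene
Conditions: CBr4, PPh3, CH2Cl2, 0 °C
Reagents that add atoms: carbon tetrabromide, BrC(Br)(Br)Br
Why: Appel bromination displaces the activated primary allylic oxygen by SN2 at 0 °C and should leave the Z-alkene in place.

Step 2
Reactants: 3 3-bromofuran
Product: 5 3-chlorofuran, via furan-3-yllithium 4 (not isolated)
Conditions: n-BuLi, Et2O, −78 °C; C2Cl6, −78 → 0 °C; distilled as a solution
Reagents that add atoms: hexachloroethane, ClC(Cl)(Cl)C(Cl)(Cl)Cl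
Why: Bromine–lithium exchange gives the 3-lithiofuran, stable at −78 °C, and electrophilic chlorine transfer from hexachloroethane puts the future C10 chlorine on the ring.

Step 3
Reactants: 5 3-chlorofuran
Product: 7 2-bromo-3-chlorofuran, via (3-chlorofuran-2-yl)lithium 6 (not isolated)
Conditions: LDA, THF, −78 °C; BrCl2C–CCl2Br, −78 → 0 °C
Reagents that add atoms: 1,2-dibromo-1,1,2,2-tetrachloroethane, BrC(Cl)(Cl)C(Cl)(Cl)Br
Why: Directed lithiation occurs at C2, the α-position flanked by O and Cl, and bromination there blocks C2 and stores the handle for the later regiospecific lithiation.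

Step 4
Reactants: 7 2-bromo-3-chlorofuran; 2 (2Z)-1-bromooct-2-ene
Product: 9 2-bromo-3-chloro-5-[(2Z)-oct-2-en-1-yl]furan, via (5-bromo-4-chlorofuran-2-yl)lithium 8 (not isolated)
Conditions: LDA, THF, −78 °C; then 2, −78 → −30 °C
Reagents that add atoms: (2Z)-1-bromooct-2-ene (2), CCCCC/C=C\CBr
Why: LDA removes the only remaining α-proton (C5) and the furyllithium is alkylated by the primary allylic bromide by SN2 with retention of the Z geometry, installing C13–C20.

Step 5
Reactants: 10 dimethyl (4S,5S)-2,2-dimethyl-1,3-dioxolane-4,5-dicarboxylate (acetonide of dimethyl D-tartrate)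
Product: 11 (4S,5S)-N4,N5-dimethoxy-N4,N5,2,2-tetramethyl-1,3-dioxolane-4,5-dicarboxamide
Conditions: MeNH(OMe)·HCl, i-PrMgCl, THF, −20 → 0 °C
Reagents that add atoms: N,O-dimethylhydroxylamine hydrochloride, CNOC.Cl
Why: Aminolysis of both esters by the magnesium amide gives the bis-Weinreb amide without touching the trans-dioxolane stereocentres (future C6 and C7).

Step 6
Reactants: 9 2-bromo-3-chloro-5-[(2Z)-oct-2-en-1-yl]furan; 11 (4S,5S)-N4,N5-dimethoxy-N4,N5,2,2-tetramethyl-1,3-dioxolane-4,5-dicarboxamide; 12 4-bromo-1,1,1-trimethoxybutane (trimethyl 4-bromoorthobutyrate)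
Product: 17 methyl 5-[(4S,5S)-5-{3-chloro-5-[(2Z)-oct-2-en-1-yl]furan-2-carbonyl}-2,2-dimethyl-1,3-dioxolan-4-yl]-5-oxopentanoate, via {3-chloro-5-[(2Z)-oct-2-en-1-yl]furan-2-yl}lithium 13 (not isolated), via (4,4,4-trimethoxybutyl)magnesium bromide 14 (not isolated), via lithium {3-chloro-5-[(2Z)-oct-2-en-1-yl]furan-2-yl}{(4S,5S)-5-[methoxy(methyl)carbamoyl]-2,2-dimethyl-1,3-dioxolan-4-yl}[methoxy(methyl)amino]methanolate 15 (not isolated), via 1-[(4S,5S)-5-{3-chloro-5-[(2Z)-oct-2-en-1-yl]furan-2-carbonyl}-2,2-dimethyl-1,3-dioxolan-4-yl]-5,5,5-trimethoxypentan-1-one 16 (not isolated)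
Conditions: 9, n-BuLi, THF, −78 °C; add to 11 (excess), −78 °C; then 14 (from 12, Mg, THF), −78 → 0 °C; aq. NH4Cl, then 0.5 M HCl
Reagents that add atoms: bis-amide 11, CON(C)C(=O)[C@H]1OC(C)(C)O[C@@H]1C(=O)N(C)OC; orthoester bromide 12, COC(OC)(OC)CCCBr; water (work-up), O
Why: Two Weinreb ketone syntheses in one flask: the furyllithium from bromine–lithium exchange acylates one amide to a stable tetrahedral chelate that masks the C8 ketone while the Grignard reagent acylates the second amide (C4–C5), and the acidic work-up releases both ketones and turns the orthoester into the methyl ester without touching a stereocentre.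

Step 7
Reactants: 17 methyl 5-[(4S,5S)-5-{3-chloro-5-[(2Z)-oct-2-en-1-yl]furan-2-carbonyl}-2,2-dimethyl-1,3-dioxolan-4-yl]-5-oxopentanoate
Product: 18 methyl (5S)-5-[(4R,5R)-5-{(RS)-{3-chloro-5-[(2Z)-oct-2-en-1-yl]furan-2-yl}(hydroxy)methyl}-2,2-dimethyl-1,3-dioxolan-4-yl]-5-hydroxypentanoate (both C8 epimers)
Conditions: L-Selectride, THF, −78 °C; neutral aqueous work-up; used at once
Reagents that add atoms: none
Why: Felkin–Anh reduction with the bulky, non-chelating hydride should add to the C5 ketone anti to the C6–O bond of the dioxolane to give the 5,6-syn (5S) alcohol, while the furyl ketone is reduced without need for control because C8 is planarised in step 9.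

Step 8
Reactants: 18 methyl (5S)-5-[(4R,5R)-5-{(RS)-{3-chloro-5-[(2Z)-oct-2-en-1-yl]furan-2-yl}(hydroxy)methyl}-2,2-dimethyl-1,3-dioxolan-4-yl]-5-hydroxypentanoate
Product: 19 methyl (5S)-5-acetoxy-5-[(4R,5S)-5-{(RS)-acetoxy{3-chloro-5-[(2Z)-oct-2-en-1-yl]furan-2-yl}methyl}-2,2-dimethyl-1,3-dioxolan-4-yl]pentanoate
Conditions: Ac2O, pyridine, DMAP (cat.), CH2Cl2, 0 °C → rt
Reagents that add atoms: acetic anhydride, CC(=O)OC(C)=O
Why: DMAP-catalysed acetylation of both secondary alcohols installs the C5 acetate of the target, forestalls δ-lactonisation, and makes the furfuryl C8 oxygen the leaving group for step 9.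

Step 9
Reactants: 19 methyl (5S)-5-acetoxy-5-[(4R,5S)-5-{(RS)-acetoxy{3-chloro-5-[(2Z)-oct-2-en-1-yl]furan-2-yl}methyl}-2,2-dimethyl-1,3-dioxolan-4-yl]pentanoate
Product: 21 methyl (5S)-5-acetoxy-5-[(4R,5R)-5-[(1R,5S)-3-chloro-5-hydroxy-5-[(2Z)-oct-2-en-1-yl]-2-oxocyclopent-3-en-1-yl]-2,2-dimethyl-1,3-dioxolan-4-yl]pentanoate, via its C8 epimer methyl (5S)-5-acetoxy-5-[(4R,5R)-5-[(1S,5S)-3-chloro-5-hydroxy-5-[(2Z)-oct-2-en-1-yl]-2-oxocyclopent-3-en-1-yl]-2,2-dimethyl-1,3-dioxolan-4-yl]pentanoate 20 (not isolated)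
Conditions: ZnCl2, acetone–H2O (2:1), 60 °C; extractive work-up; then KOAc, MeOH, 23 °C
Reagents that add atoms: water, O
Why: ZnCl2-assisted ionisation of the furfuryl acetate (either C8 epimer) gives one 2-alkylidene-2H-furanium ion, water adds at furan C5 (= C12), the hemiketal opens to the 1,4-dihydroxy-3-chloropentadienyl cation, and this closes C8–C12 and loses a proton to the 2-chloroenone, which is the Piancatelli rearrangement of a 5-substituted furan-2-yl carbinol derivative. The ring is closed by a thermally allowed conrotatory 4π electrocyclisation of that cation (Nazarov type), not by an enolate aldol. With the C7 chain and the C12 hydroxyl both "out", as in Piancatelli closures generally, C8 should first form with its chain trans to OH (20); C8 is α to the ketone and is then equilibrated through the enol by KOAc to the trans-dialkyl arrangement 21, as 8-iso-PGE goes to PGE. C12 is fixed by the sense of conrotation, which C7 should dictate: H-7 eclipses the C8=C9 enol bond (A1,3 strain with O9–H), the acetal carbon C6 lies anti to the forming bond and O7 outside, so the bond forms on the face that gives (12S). The step needs water to add at C12 rather than C8 (attack at C8 only returns the carbinol) and needs the acetonide to survive, which acetone as co-solvent should secure; the acetal-type O7 and the remote C5 acetate cannot give an acyloxonium ion with C8.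

Step 10
Reactants: 21 methyl (5S)-5-acetoxy-5-[(4R,5R)-5-[(1R,5S)-3-chloro-5-hydroxy-5-[(2Z)-oct-2-en-1-yl]-2-oxocyclopent-3-en-1-yl]-2,2-dimethyl-1,3-dioxolan-4-yl]pentanoate
Product: 22 methyl (5S,6S,7R)-5-acetoxy-7-[(1R,5S)-3-chloro-5-hydroxy-5-[(2Z)-oct-2-en-1-yl]-2-oxocyclopent-3-en-1-yl]-6,7-dihydroxyheptanoate
Conditions: TFA–H2O–THF (8:1:1), 0 °C → rt; used crude
Reagents that add atoms: none
Why: Acid hydrolysis of the trans-acetonide frees the 6,7-diol; the tertiary C12–OH should not ionise (its cation would be α to the enone) and any acetyl migration is harmless because all three positions end acetylated.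

Step 11
Reactants: 22 methyl (5S,6S,7R)-5-acetoxy-7-[(1R,5S)-3-chloro-5-hydroxy-5-[(2Z)-oct-2-en-1-yl]-2-oxocyclopent-3-en-1-yl]-6,7-dihydroxyheptanoate
Product: 23 punaglandin 2, methyl (5S,6R,7R)-5,6,7-triacetoxy-7-[(1R,5S)-3-chloro-5-hydroxy-5-[(2Z)-oct-2-en-1-yl]-2-oxocyclopent-3-en-1-yl]heptanoate
Conditions: Ac2O, pyridine, CH2Cl2, 0 °C → rt (no DMAP)
Reagents that add atoms: acetic anhydride, CC(=O)OC(C)=O
Why: Acetylation without DMAP should esterify the two secondary alcohols and leave the hindered tertiary C12–OH free, the low temperature limiting E1cB loss of the 7-acetate.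

Compound list
1 | (2Z)-oct-2-en-1-ol | CCCCC/C=C\CO | starting material
2 | (2Z)-1-bromooct-2-ene | CCCCC/C=C\CBr | intermediate
3 | 3-bromofuran | Brc1ccoc1 | starting material
4 | furan-3-yllithium | [Li]c1ccoc1 | intermediate
5 | 3-chlorofuran | Clc1ccoc1 | intermediate
6 | (3-chlorofuran-2-yl)lithium | [Li]c1occc1Cl | intermediate
7 | 2-bromo-3-chlorofuran | Brc1occc1Cl | intermediate
8 | (5-bromo-4-chlorofuran-2-yl)lithium | [Li]c1cc(Cl)c(Br)o1 | intermediate
9 | 2-bromo-3-chloro-5-[(2Z)-oct-2-en-1-yl]furan | CCCCC/C=C\Cc1cc(Cl)c(Br)o1 | intermediate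
10 | dimethyl (4S,5S)-2,2-dimethyl-1,3-dioxolane-4,5-dicarboxylate | COC(=O)[C@H]1OC(C)(C)O[C@@H]1C(=O)OC | starting material
11 | (4S,5S)-N4,N5-dimethoxy-N4,N5,2,2-tetramethyl-1,3-dioxolane-4,5-dicarboxamide | CON(C)C(=O)[C@H]1OC(C)(C)O[C@@H]1C(=O)N(C)OC | intermediate
12 | 4-bromo-1,1,1-trimethoxybutane | COC(OC)(OC)CCCBr | starting material
13 | {3-chloro-5-[(2Z)-oct-2-en-1-yl]furan-2-yl}lithium | CCCCC/C=C\Cc1cc(Cl)c([Li])o1 | intermediate
14 | (4,4,4-trimethoxybutyl)magnesium bromide | COC(OC)(OC)CCC[Mg]Br | intermediate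
15 | lithium {3-chloro-5-[(2Z)-oct-2-en-1-yl]furan-2-yl}{(4S,5S)-5-[methoxy(methyl)carbamoyl]-2,2-dimethyl-1,3-dioxolan-4-yl}[methoxy(methyl)amino]methanolate | CCCCC/C=C\Cc1cc(Cl)c(o1)C([O-])(N(C)OC)[C@H]1OC(C)(C)O[C@@H]1C(=O)N(C)OC.[Li+] | intermediate
16 | 1-[(4S,5S)-5-{3-chloro-5-[(2Z)-oct-2-en-1-yl]furan-2-carbonyl}-2,2-dimethyl-1,3-dioxolan-4-yl]-5,5,5-trimethoxypentan-1-one | CCCCC/C=C\Cc1cc(Cl)c(o1)C(=O)[C@H]1OC(C)(C)O[C@@H]1C(=O)CCCC(OC)(OC)OC | intermediate
17 | methyl 5-[(4S,5S)-5-{3-chloro-5-[(2Z)-oct-2-en-1-yl]furan-2-carbonyl}-2,2-dimethyl-1,3-dioxolan-4-yl]-5-oxopentanoate | CCCCC/C=C\Cc1cc(Cl)c(o1)C(=O)[C@H]1OC(C)(C)O[C@@H]1C(=O)CCCC(=O)OC | intermediate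
18 | methyl (5S)-5-[(4R,5R)-5-{(RS)-{3-chloro-5-[(2Z)-oct-2-en-1-yl]furan-2-yl}(hydroxy)methyl}-2,2-dimethyl-1,3-dioxolan-4-yl]-5-hydroxypentanoate | CCCCC/C=C\Cc1cc(Cl)c(o1)C(O)[C@H]1OC(C)(C)O[C@@H]1[C@H](CCCC(=O)OC)O | intermediate
19 | methyl (5S)-5-acetoxy-5-[(4R,5S)-5-{(RS)-acetoxy{3-chloro-5-[(2Z)-oct-2-en-1-yl]furan-2-yl}methyl}-2,2-dimethyl-1,3-dioxolan-4-yl]pentanoate | CCCCC/C=C\Cc1cc(Cl)c(o1)C(OC(C)=O)[C@H]1OC(C)(C)O[C@@H]1[C@H](CCCC(=O)OC)OC(C)=O | intermediate
20 | methyl (5S)-5-acetoxy-5-[(4R,5R)-5-[(1S,5S)-3-chloro-5-hydroxy-5-[(2Z)-oct-2-en-1-yl]-2-oxocyclopent-3-en-1-yl]-2,2-dimethyl-1,3-dioxolan-4-yl]pentanoate | CCCCC/C=C\C[C@@]1(O)C=C(Cl)C(=O)[C@H]1[C@H]2OC(C)(C)O[C@@H]2[C@H](CCCC(=O)OC)OC(C)=O | intermediate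
21 | methyl (5S)-5-acetoxy-5-[(4R,5R)-5-[(1R,5S)-3-chloro-5-hydroxy-5-[(2Z)-oct-2-en-1-yl]-2-oxocyclopent-3-en-1-yl]-2,2-dimethyl-1,3-dioxolan-4-yl]pentanoate | CCCCC/C=C\C[C@@]1(O)C=C(Cl)C(=O)[C@@H]1[C@H]2OC(C)(C)O[C@@H]2[C@H](CCCC(=O)OC)OC(C)=O | intermediate
22 | methyl (5S,6S,7R)-5-acetoxy-7-[(1R,5S)-3-chloro-5-hydroxy-5-[(2Z)-oct-2-en-1-yl]-2-oxocyclopent-3-en-1-yl]-6,7-dihydroxyheptanoate | CCCCC/C=C\C[C@@]1(O)C=C(Cl)C(=O)[C@@H]1[C@@H](O)[C@H](O)[C@H](CCCC(=O)OC)OC(C)=O | intermediate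
23 | punaglandin 2, methyl (5S,6R,7R)-5,6,7-triacetoxy-7-[(1R,5S)-3-chloro-5-hydroxy-5-[(2Z)-oct-2-en-1-yl]-2-oxocyclopent-3-en-1-yl]heptanoate | CCCCC/C=C\C[C@@]1(O)C=C(Cl)C(=O)[C@@H]1[C@@H](OC(C)=O)[C@H](OC(C)=O)[C@H](CCCC(=O)OC)OC(C)=O | target

Total step count: 11.
Longest linear sequence: 9 (3-bromofuran to 23: steps 2, 3, 4, 6, 7, 8, 9, 10, 11).

Steps most likely to fail

Step 9. The conrotation may show poor or reversed facial selectivity with respect to C7, so that C12 comes out as the wrong epimer, and part of the furfuryl cation may be lost by proton loss toward C7 or C13 before water adds. The fallback sets out from 19 and comes back at 21, and replaces kinetic control by a reversible aldol. The rearrangement is run as above and the unwanted trans-dialkyl diastereomer, methyl (5S)-5-acetoxy-5-[(4R,5R)-5-[(1S,5R)-3-chloro-5-hydroxy-5-[(2Z)-oct-2-en-1-yl]-2-oxocyclopent-3-en-1-yl]-2,2-dimethyl-1,3-dioxolan-4-yl]pentanoate F1, is separated. Catalytic DBU in toluene should open its tertiary aldol by retro-aldol to the cis-enedione, methyl (5S)-5-acetoxy-5-[(4S,5R)-5-[(3E,7Z)-3-chloro-2,5-dioxotrideca-3,7-dien-1-yl]-2,2-dimethyl-1,3-dioxolan-4-yl]pentanoate F2. This recloses to a mixture of F1 and 21, from which 21 is removed and F1 recycled.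

Step 6. The one-flask double addition may go unevenly (bis-furyl or bis-alkyl ketones), and base may epimerise the α-alkoxy carbons. The fallback sets out from 11 and comes back at 19; the two carbonyl groups are handled in separate operations and the furan is joined to an aldehyde instead of an amide.
- Grignard reagent 14 alone adds to 11 to give (4S,5S)-N-methoxy-N,2,2-trimethyl-5-(5,5,5-trimethoxypentanoyl)-1,3-dioxolane-4-carboxamide F3.
- Acidic work-up gives methyl 5-[(4S,5S)-5-[methoxy(methyl)carbamoyl]-2,2-dimethyl-1,3-dioxolan-4-yl]-5-oxopentanoate F4.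
- L-Selectride gives methyl (5S)-5-hydroxy-5-[(4R,5S)-5-[methoxy(methyl)carbamoyl]-2,2-dimethyl-1,3-dioxolan-4-yl]pentanoate F5.
- Ac2O/pyridine gives methyl (5S)-5-acetoxy-5-[(4R,5S)-5-[methoxy(methyl)carbamoyl]-2,2-dimethyl-1,3-dioxolan-4-yl]pentanoate F6.
- Cp2Zr(H)Cl reduces the remaining Weinreb amide to methyl (5S)-5-acetoxy-5-[(4R,5S)-5-formyl-2,2-dimethyl-1,3-dioxolan-4-yl]pentanoate F7.
- Furyllithium 13 (from 9, n-BuLi, −78 °C) adds to the aldehyde to give methyl (5S)-5-acetoxy-5-[(4R,5R)-5-{(RS)-{3-chloro-5-[(2Z)-oct-2-en-1-yl]furan-2-yl}(hydroxy)methyl}-2,2-dimethyl-1,3-dioxolan-4-yl]pentanoate F8.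
- Acetylation of F8 gives 19.

Step 4. Lithiofuran 8 may undergo halogen dance before it is trapped, and the allylic alkylation may leak to SN2′ attack or to the E isomer. The fallback sets out from 7 and comes back at 9, building the Z-alkene on the furan instead of importing it. Lithiofuran 8 is trapped at −78 °C with oxirane/BF3·OEt2 to give 2-(5-bromo-4-chlorofuran-2-yl)ethan-1-ol F9. Dess–Martin oxidation gives 2-(5-bromo-4-chlorofuran-2-yl)acetaldehyde F10, used crude. A Z-selective Wittig reaction with the ylide from hexyltriphenylphosphonium bromide (NaHMDS, THF, −78 °C) then gives 9.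

Further compounds
F1 | step 9 | methyl (5S)-5-acetoxy-5-[(4R,5R)-5-[(1S,5R)-3-chloro-5-hydroxy-5-[(2Z)-oct-2-en-1-yl]-2-oxocyclopent-3-en-1-yl]-2,2-dimethyl-1,3-dioxolan-4-yl]pentanoate | CCCCC/C=C\C[C@]1(O)C=C(Cl)C(=O)[C@H]1[C@H]2OC(C)(C)O[C@@H]2[C@H](CCCC(=O)OC)OC(C)=O
F2 | step 9 | methyl (5S)-5-acetoxy-5-[(4S,5R)-5-[(3E,7Z)-3-chloro-2,5-dioxotrideca-3,7-dien-1-yl]-2,2-dimethyl-1,3-dioxolan-4-yl]pentanoate | CCCCC/C=C\CC(=O)/C=C(Cl)\C(=O)C[C@H]1OC(C)(C)O[C@@H]1[C@H](CCCC(=O)OC)OC(C)=O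
F3 | step 6 | (4S,5S)-N-methoxy-N,2,2-trimethyl-5-(5,5,5-trimethoxypentanoyl)-1,3-dioxolane-4-carboxamide | CON(C)C(=O)[C@H]1OC(C)(C)O[C@@H]1C(=O)CCCC(OC)(OC)OC
F4 | step 6 | methyl 5-[(4S,5S)-5-[methoxy(methyl)carbamoyl]-2,2-dimethyl-1,3-dioxolan-4-yl]-5-oxopentanoate | CON(C)C(=O)[C@H]1OC(C)(C)O[C@@H]1C(=O)CCCC(=O)OC
F5 | step 6 | methyl (5S)-5-hydroxy-5-[(4R,5S)-5-[methoxy(methyl)carbamoyl]-2,2-dimethyl-1,3-dioxolan-4-yl]pentanoate | CON(C)C(=O)[C@H]1OC(C)(C)O[C@@H]1[C@H](CCCC(=O)OC)O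
F6 | step 6 | methyl (5S)-5-acetoxy-5-[(4R,5S)-5-[methoxy(methyl)carbamoyl]-2,2-dimethyl-1,3-dioxolan-4-yl]pentanoate | CON(C)C(=O)[C@H]1OC(C)(C)O[C@@H]1[C@H](CCCC(=O)OC)OC(C)=O
F7 | step 6 | methyl (5S)-5-acetoxy-5-[(4R,5S)-5-formyl-2,2-dimethyl-1,3-dioxolan-4-yl]pentanoate | O=C[C@H]1OC(C)(C)O[C@@H]1[C@H](CCCC(=O)OC)OC(C)=O
F8 | step 6 | methyl (5S)-5-acetoxy-5-[(4R,5R)-5-{(RS)-{3-chloro-5-[(2Z)-oct-2-en-1-yl]furan-2-yl}(hydroxy)methyl}-2,2-dimethyl-1,3-dioxolan-4-yl]pentanoate | CCCCC/C=C\Cc1cc(Cl)c(o1)C(O)[C@H]1OC(C)(C)O[C@@H]1[C@H](CCCC(=O)OC)OC(C)=O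
F9 | step 4 | 2-(5-bromo-4-chlorofuran-2-yl)ethan-1-ol | OCCc1cc(Cl)c(Br)o1
F10 | step 4 | 2-(5-bromo-4-chlorofuran-2-yl)acetaldehyde | O=CCc1cc(Cl)c(Br)o1
A1 | direct plan | (R)-4-(tert-butyldimethylsilyloxy)cyclopent-2-en-1-one | O=C1C=C[C@H](O[Si](C)(C)C(C)(C)C)C1
A2 | direct plan | (4S)-2-chloro-4-[(2Z)-oct-2-en-1-yl]-4-(trimethylsilyloxy)cyclopent-2-en-1-one | CCCCC/C=C\C[C@@]1(O[Si](C)(C)C)C=C(Cl)C(=O)C1
A3 | direct plan | methyl (5E)-7-oxohept-5-enoate | COC(=O)CCC/C=C/C=O
A4 | direct plan | methyl (5E,7S)-7-[(1R,5S)-3-chloro-5-[(2Z)-oct-2-en-1-yl]-2-oxo-5-(trimethylsilyloxy)cyclopent-3-en-1-yl]-7-hydroxyhept-5-enoate | CCCCC/C=C\C[C@@]1(O[Si](C)(C)C)C=C(Cl)C(=O)[C@@H]1[C@@H](O)/C=C/CCCC(=O)OC
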